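The C16 acyl chain is cut at C11–C12 and C14–C15. The segment C12–C13–C14, a carbinol carbon between two methylenes that each run on as a straight chain, is the carbon–oxygen framework of a chiral C3 epoxide; the phloroglucinol ring is attached last at C1. 11-Bromoundec-1-ene 1 gives Grignard reagent 2. In one flask (S)-epichlorohydrin 3 is opened by ethylmagnesium bromide 4, base recloses the chloro alkoxide to a new terminal epoxide, and 2 opens that. Both C–C bonds form in one operation and C13 arrives as S without any stereocentre being created. The precursors are only 3 and two simple Grignard reagents.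

Key step: step 2

Remark: chain carbons are numbered from the ketone carbon (C1) to the methyl group (C16), so the carbinol carbon is C13; ethylmagnesium bromide 4 is taken as the commercial titrated solution.

Step 1
Reactants: 1 11-bromoundec-1-ene
Product: 2 undec-10-enylmagnesium bromide (THF solution, titrated)
Conditions: Mg turnings (1.5 equiv), I2 (cat.), THF, slow addition, 25 → 45 °C
Reagents that add atoms: magnesium, [Mg]
Why: Grignard formation by insertion of magnesium into the primary C–Br bond, in which the remote terminal alkene is inert and slow addition of dilute bromide limits Wurtz coupling; no stereocentre is involved.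

Step 2
Reactants: 3 (S)-epichlorohydrin, 4 ethylmagnesium bromide, 2 undec-10-enylmagnesium bromide
Product: 8 (S)-hexadec-15-en-4-ol, via bromomagnesium (S)-1-chloropentan-2-olate 5 (not isolated), via potassium (S)-1-chloropentan-2-olate 6 (not isolated), via (S)-2-propyloxirane 7 (not isolated)
Conditions: 3, CuI (5 mol %), THF, −40 °C, 4 (1.05 equiv), → −20 °C; KOtBu (2.1 equiv), −20 → 20 °C; CuI (10 mol %), 2 (1.5 equiv), −30 → 0 °C; 1 M HCl, 0 °C
Reagents that add atoms: none
Why: The ethylcopper species generated from 4 and CuI opens the oxirane of 3 by SN2 attack at its unsubstituted CH2 (the future C14), which makes the C14–C15 bond and leaves chloro alkoxide 5. KOtBu strips the halide from magnesium, parks the metal as Mg(OtBu)2 and leaves potassium alkoxide 6, which displaces the neighbouring primary chloride in a 3-exo-tet closure to give oxirane 7 in solution, so this volatile epoxide is never isolated. The organocopper species formed from 2 and fresh CuI then opens 7 at its terminal CH2 (the future C12), which makes the C11–C12 bond and consumes the ring, so no ring formed here survives. The closest known reaction types are the copper-catalysed Grignard opening of terminal epoxides and the base-induced closure of a chlorohydrin to an epoxide, both established on epichlorohydrin with isolation in between and only telescoped here. No stereocentre is created: the C13–O bond is never broken, so the configuration of 3 is relayed, and the product is S because the ethyl arm is attached first. The step needs terminal regioselectivity in both openings and attack on the epoxide in preference to the C–Cl bond (direct chloride displacement would lead to the enantiomeric epoxide); copper catalysis at low temperature and the unhindered primary ring carbon of each monosubstituted oxirane should secure both.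

Step 3
Reactants: 8 (S)-hexadec-15-en-4-ol
Product: 9 (S)-hexadec-15-en-4-yl acetate
Conditions: Ac2O (1.5 equiv), pyridine, DMAP (5 mol %), CH2Cl2, 0 → 20 °C
Reagents that add atoms: acetic anhydride, CC(=O)OC(C)=O
Why: DMAP-catalysed O-acetylation (nucleophilic acyl substitution) leaves the C13–O bond untouched, so the configuration is retained, and gives an ester that should withstand hydroboration, oxoammonium oxidation and AlCl3.

Step 4
Reactants: 9 (S)-hexadec-15-en-4-yl acetate
Product: 11 (S)-16-hydroxyhexadecan-4-yl acetate, via (S)-16-(9-borabicyclo[3.3.1]nonan-9-yl)hexadecan-4-yl acetate 10 (not isolated)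
Conditions: 9-BBN (1.3 equiv), THF, 0 → 20 °C; NaBO3·4H2O (5 equiv), H2O, 20 °C
Reagents that add atoms: sodium perborate tetrahydrate (NaBO3·4H2O), [Na+].[O-]OB=O.O.O.O.O
Why: Hydroboration–oxidation, in which 9-BBN places boron on the terminal carbon (the future C1) of the monosubstituted alkene without reducing the acetate at room temperature, and NaBO3 oxidises the C–B bond under conditions mild enough to keep the ester.

Step 5
Reactants: 11 (S)-16-hydroxyhexadecan-4-yl acetate
Product: 12 (S)-13-acetoxyhexadecanoic acid
Conditions: TEMPO (0.2 equiv), PhI(OAc)2 (2.5 equiv), MeCN/CH2Cl2/H2O, 20 °C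
Reagents that add atoms: water, O
Why: TEMPO/PhI(OAc)2 oxoammonium oxidation takes the primary alcohol through the aldehyde hydrate to the carboxylic acid, while the secondary acetate and the remote stereocentre are inert to it.

Step 6
Reactants: 12 (S)-13-acetoxyhexadecanoic acid, 13 phloroglucinol
Product: 15 (S)-16-oxo-16-(2,4,6-trihydroxyphenyl)hexadecan-4-yl acetate, via (S)-13-acetoxyhexadecanoyl chloride 14 (not isolated)
Conditions: (COCl)2 (1.3 equiv), DMF (cat.), CH2Cl2, 0 → 20 °C, evaporate; 13 (anhydrous, 1.5 equiv), AlCl3 (5 equiv), CH2Cl2/MeNO2, 0 → 25 °C; ice, 1 M HCl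
Reagents that add atoms: none
Why: Friedel–Crafts acylation, in which the AlCl3-activated acid chloride attacks one of the three equivalent, strongly activated ring CH positions of phloroglucinol, the ketone formed deactivates the ring against a second acylation, and an unactivated secondary acetate should not be ionised by AlCl3 in nitromethane at room temperature.

Step 7
Reactants: 15 (S)-16-oxo-16-(2,4,6-trihydroxyphenyl)hexadecan-4-yl acetate
Product: 16 (S)-13-hydroxy-1-(2,4,6-trihydroxyphenyl)hexadecan-1-one
Conditions: LiOH·H2O (6 equiv), degassed THF/MeOH/H2O, Ar, 20 °C; 1 M HCl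
Reagents that add atoms: none
Why: Ester saponification by acyl–oxygen cleavage frees the C13 hydroxyl with retention because the alkyl C–O bond is not broken, while the aryl ketone, conjugated with its phenolates, should not react with hydroxide at room temperature and exclusion of air protects the electron-rich ring.

Compound list
1 | 11-bromoundec-1-ene | C=CCCCCCCCCCBr | starting material
2 | undec-10-enylmagnesium bromide | C=CCCCCCCCCC[Mg]Br | intermediate
3 | (S)-epichlorohydrin, (S)-2-(chloromethyl)oxirane | ClC[C@@H]1CO1 | starting material
4 | ethylmagnesium bromide | CC[Mg]Br | starting material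
5 | bromomagnesium (S)-1-chloropentan-2-olate | ClC[C@@H](O[Mg]Br)CCC | intermediate
6 | potassium (S)-1-chloropentan-2-olate | ClC[C@@H]([O-])CCC.[K+] | intermediate
7 | (S)-2-propyloxirane | CCC[C@H]1CO1 | intermediate
8 | (S)-hexadec-15-en-4-ol | CCC[C@H](O)CCCCCCCCCCC=C | intermediate
9 | (S)-hexadec-15-en-4-yl acetate | CCC[C@H](OC(C)=O)CCCCCCCCCCC=C | intermediate
10 | (S)-16-(9-borabicyclo[3.3.1]nonan-9-yl)hexadecan-4-yl acetate | CCC[C@H](OC(C)=O)CCCCCCCCCCCCB1C2CCCC1CCC2 | intermediate
11 | (S)-16-hydroxyhexadecan-4-yl acetate | CCC[C@H](OC(C)=O)CCCCCCCCCCCCO | intermediate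
12 | (S)-13-acetoxyhexadecanoic acid | CCC[C@H](OC(C)=O)CCCCCCCCCCCC(=O)O | intermediate
13 | phloroglucinol, benzene-1,3,5-triol | Oc1cc(O)cc(O)c1 | starting material
14 | (S)-13-acetoxyhexadecanoyl chloride | CCC[C@H](OC(C)=O)CCCCCCCCCCCC(=O)Cl | intermediate
15 | (S)-16-oxo-16-(2,4,6-trihydroxyphenyl)hexadecan-4-yl acetate | CCC[C@H](OC(C)=O)CCCCCCCCCCCC(=O)c1c(O)cc(O)cc1O | intermediate
16 | (S)-13-hydroxy-1-(2,4,6-trihydroxyphenyl)hexadecan-1-one | CCC[C@H](O)CCCCCCCCCCCC(=O)c1c(O)cc(O)cc1O | target

Total step count: 7. Longest linear sequence: 7 steps (1 → 2 → 8 → 9 → 11 → 12 → 15 → 16).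

Steps most likely to fail

Step 2. The closure of the chloro alkoxide may stay incomplete in the magnesium-rich medium, halide may reopen the new epoxide, leftover ethyl reagent may consume it, and any direct displacement of chloride in the first stage would erode the enantiomeric purity. The fallback reverses the order of the two openings on the mirror-image linchpin, so that both intermediates are non-volatile and can be isolated and purified in separate flasks. It sets out from 2: copper-catalysed addition of 2 to (R)-epichlorohydrin F1 (CuI, THF, −40 °C) should give (R)-1-chlorotetradec-13-en-2-ol F2. Closure with powdered NaOH in Et2O should give (R)-2-(dodec-11-en-1-yl)oxirane F3. Opening of F3 with 4 and CuI at its terminal CH2 comes back to the route at 8, with the S configuration because the two arms are attached in the opposite order to the opposite enantiomer.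

Step 6. O-acylation or a second C-acylation of phloroglucinol, poor solubility of the aluminium phenolates, or Lewis-acid loss of the secondary acetate by ionisation may lower the yield. The fallback replaces the Friedel–Crafts acylation by a Houben–Hoesch reaction and sets out from 11. One-pot oxidation with TEMPO, PhI(OAc)2 and NH4OAc in MeCN/H2O should give (S)-15-cyanopentadecan-4-yl acetate F4. Condensation of F4 with 13 under ZnCl2 and HCl gas in Et2O at 0 °C should give (S)-13-acetoxy-1-(2,4,6-trihydroxyphenyl)hexadecan-1-iminium chloride F5, which cannot be acylated a second time. Hydrolysis of F5 in hot water comes back to the route at 15; any ester cleaved during this hydrolysis gives material that step 7 converts as well.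

Step 4. Partial cleavage or reduction of the acetate during hydroboration and oxidative work-up, or sluggish oxidation of the hindered borane, may give mixtures. The fallback hydroborates before any ester is present and sets out from 8. 9-BBN (2.2 equiv) followed by NaOH/H2O2 should give (S)-hexadecane-1,13-diol F6. Primary-selective oxidation with TEMPO, NaClO2 and catalytic NaOCl in buffered MeCN should give (S)-13-hydroxyhexadecanoic acid F7. Acetylation of F7 with Ac2O/pyridine, with an aqueous NaHCO3 work-up to hydrolyse the mixed anhydride, comes back to the route at 12.

Further compounds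
F1 | step 2 | (R)-epichlorohydrin | ClC[C@H]1CO1
F2 | step 2 | (R)-1-chlorotetradec-13-en-2-ol | ClC[C@H](O)CCCCCCCCCCC=C
F3 | step 2 | (R)-2-(dodec-11-en-1-yl)oxirane | C=CCCCCCCCCCC[C@@H]1CO1
F4 | step 6 | (S)-15-cyanopentadecan-4-yl acetate | CCC[C@H](OC(C)=O)CCCCCCCCCCCC#N
F5 | step 6 | (S)-13-acetoxy-1-(2,4,6-trihydroxyphenyl)hexadecan-1-iminium chloride | CCC[C@H](OC(C)=O)CCCCCCCCCCCC(=[NH2+])c1c(O)cc(O)cc1O.[Cl-]
F6 | step 4 | (S)-hexadecane-1,13-diol | CCC[C@H](O)CCCCCCCCCCCCO
F7 | step 4 | (S)-13-hydroxyhexadecanoic acid | CCC[C@H](O)CCCCCCCCCCCC(=O)O
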